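Free monomer cannot vanish, yet in the west run at 6.00 d free monomer and monomer in chains together make 23.8 % of the charge. I read the missing part as free monomer taken one for one by protic impurity, which in the flask is the limiting reagent of this loss, being charged at less than the free monomer.

the same everywhere: initiator 26 mM

|  | free monomer | protic impurity | remark | time |
|---|---|---|---|---|
| north-west | 0.13 M | 0.13 M | run made earlier |  |
| east | 0.20 M | 0.13 M | run made earlier |  |
| west | 0.26 M | 0.26 M | run made earlier |  |
| flask | 0.26 M | 0.130 M |  | 10 d |

- north-west (time / d: monomer in chains / %, free monomer / %): 0.500: 5.7, 73.8; 0.833: 8.7, 59.9; 1.67: 13.9, 42.1; 3.00: 17.5, 26.4; 6.00: 21.2, 11.4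
- east (time / d: monomer in chains / %, free monomer / %): 1.25: 16.9, 49.1; 2.50: 23.4, 32.8; 4.00: 26.5, 23.6; 5.00: 27.7, 19.6; 6.00: 28.5, 16.1
- west (time / d: monomer in chains / %, free monomer / %): 1.25: 14.9, 32.0; 2.50: 17.2, 16.1; 4.00: 18.5, 10.0; 5.00: 18.6, 7.0; 6.00: 18.7, 5.1

(standard deviation of a reading: 0.5 percentage points)

- the average divides the monomer in chains by the number of chains begun, living and dead together
- the numbers in the tables scatter with a standard deviation of 0.5 percentage points
- the earlier runs do not show the number of chains; that part of a forecast is a guess

* average number of monomer units in a chain (chains begun, living or dead) at 10 d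
* part of the free monomer that has reacted at 10 d

For the flask I called 50.0 % the quench ceiling: the charge of protic impurity as a part of the charge of free monomer. That was my first way to the loss at 10 d. My second worked with the fraction left. In the east run at 6.00 d, the missing part against that run's own ceiling left 14.8 % of the protic impurity. Carried at the same pace to 10 d, this gave 4.13 % left, so a loss of 47.9 %. The two parted by 2.1 percentage points. The ceiling cheats at this time, standing above the second number, since it counts the remaining impurity as spent. The borrowed pace errs too, but the flask is richer in free monomer, so I kept the second number.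

Of the monomer that escaped loss, 36.1 % was still free in the east run at 6.00 d, and that part fell at each reading. So I put c, the part reacted, at 81.2 % or somewhat above, and left dp unreckoned, the chains being unread.

The forecast gave 3.4 and 79 %, with the impurity “nearly used up by 10 d”.

The flask gave 6.54 and 85.5 %.

    free monomer + initiator → living end + monomer in chains (k = 0.0468 L mol⁻¹ h⁻¹)
    free monomer + living end → monomer in chains + living end, rate k2*[living end]*[free monomer] (k = 10.5 L mol⁻¹ h⁻¹)
    protic impurity + free monomer → quenched substrate (k = 0.176 L mol⁻¹ h⁻¹)
    living end → dead end (k = 0.208 h⁻¹)

The flask had not come to rest at 10 d. With 4.0 % of its protic impurity left, the ceiling counted one for one gives 48.0 %, and quenched substrate stood at 48.0 % of the free monomer charged. A neighbouring flask, the same but with 0.22 M of protic impurity, has a ceiling of 84.6 %; with 14 % left the same count gives 72.7 %, and that flask held 72.7 %. Left until 100 d, the flask reached 50.0 % quenched substrate with 0 % protic impurity, while initiator fell from 43 % to 7.05 % and free monomer to 4.80 %; c rose to 95.2 % and dp came down to 4.86.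

Readings and results come from a simulation with constants of no real substance; the scatter is artificial.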